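**Plan**

- Retrosynthesis: first both C–C bonds of the ArC7–CH2–C3(pyrone) bridge are cut (three-component union of arene, pyrone and a CH2=NMe2+ C1 unit). Then the bonds O1–C2 and C3a–C3 of the dihydrofuran are cut together, a formal (3+2) heteroannulation, back to an o-iodophenol and myrcene. The pyrone is cut at its lactone C–O bond and at the C4–C5 bond of a 3,5-diketo ester.
- Enabling feature: the ring O1–C7a–C3a–C3–C2 carries at C2 the exocyclic C(=CH2)CH2CH2CH=CMe2 group. C3–C2–C(=CH2) is therefore the intact 1,3-diene of myrcene (all ten carbons), and O1–C7a–C3a is an ortho O–C–C unit of the phloroglucinol. An aryl–Pd species adds to the diene terminus and the phenol oxygen closes on the π-allyl.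
- Forward order: the pyrone ring is made first (steps 1–2). The benzene ring is bought as phloroacetophenone and desymmetrised so that only the oxygen para to the acetyl is free, with iodine beside it (steps 3–6). The dihydrofuran ring closes last (step 7). MOM removal and the methylene bridge finish the route (steps 8–9).
- Stereochemistry: the single stereocentre, C2 (R), is created in step 7 under control of the chiral ligand on palladium and is not touched afterwards.

Key step: step 7

Remark: the chiral sulfinamide–phosphine ligand of step 7 is treated as a purchasable catalyst component; C2 of the target is R (O1 > C(=CH2) > C3 > H).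

**Route**

Step 1
Reactants: 1 methyl 3-oxopentanoate; 2 N-methoxy-N-methylpropanamide
Product: 4 methyl 4-methyl-3,5-dioxoheptanoate, via dianion 3 (not isolated)
Conditions: NaH, THF, 0 °C; n-BuLi, 0 °C; then 2, −78 → 0 °C; aq. HCl work-up
Reagents that add atoms: none
Why: Weiler-type γ-acylation of a β-keto ester dianion (Claisen-type acylation): the more basic γ-carbon of 3 attacks the Weinreb amide, whose chelated tetrahedral intermediate prevents over-addition, so the 3,5-diketo ester should be released on acidic work-up.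

Step 2
Reactants: 4 methyl 4-methyl-3,5-dioxoheptanoate
Product: 5 6-ethyl-4-hydroxy-5-methyl-2H-pyran-2-one
Conditions: DBU (1.2 equiv), toluene, reflux; then aq. HCl
Reagents that add atoms: none
Why: Base-mediated lactonisation of a 3,5-diketo ester (6-exo-trig attack of the C5 enolate oxygen on the ester, loss of methanol) followed by enolisation should give the 4-hydroxy-2-pyrone.

Step 3
Reactants: 6 1-(2,4,6-trihydroxyphenyl)ethan-1-one (phloroacetophenone, dried)
Product: 7 1-{2,6-dihydroxy-4-[(triisopropylsilyl)oxy]phenyl}ethan-1-one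
Conditions: TIPSCl (1.05 equiv), imidazole, DMF, 0 °C
Reagents that add atoms: triisopropylsilyl chloride CC(C)[Si](Cl)(C(C)C)C(C)C
Why: Selective O-silylation: the para hydroxyl is the most acidic, is not hydrogen-bonded to the acetyl carbonyl and is the least hindered, so the bulky silyl chloride should react there only.

Step 4
Reactants: 7 1-{2,6-dihydroxy-4-[(triisopropylsilyl)oxy]phenyl}ethan-1-one
Product: 8 1-{2,6-bis(methoxymethoxy)-4-[(triisopropylsilyl)oxy]phenyl}ethan-1-one
Conditions: NaH (2.5 equiv), MOMCl (2.6 equiv), THF/DMF, 0 °C → rt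
Reagents that add atoms: chloromethyl methyl ether COCCl
Why: Williamson-type MOM ether formation: NaH deprotonates both chelated ortho hydroxyls irreversibly and the phenoxides are alkylated by MOMCl, while the aryl TIPS ether should survive the anhydrous conditions.

Step 5
Reactants: 8 1-{2,6-bis(methoxymethoxy)-4-[(triisopropylsilyl)oxy]phenyl}ethan-1-one
Product: 9 1-[4-hydroxy-2,6-bis(methoxymethoxy)phenyl]ethan-1-one
Conditions: TBAF, AcOH (1:1), THF, 0 °C
Reagents that add atoms: none
Why: Fluoride-induced desilylation of an aryl silyl ether, buffered so that the phenol and not the phenoxide is released; MOM acetals are inert to fluoride.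

Step 6
Reactants: 9 1-[4-hydroxy-2,6-bis(methoxymethoxy)phenyl]ethan-1-one
Product: 10 1-[4-hydroxy-3-iodo-2,6-bis(methoxymethoxy)phenyl]ethan-1-one
Conditions: NIS (1.0 equiv), MeCN, −20 → 0 °C
Reagents that add atoms: N-iodosuccinimide O=C1CCC(=O)N1I
Why: Electrophilic aromatic iodination ortho to the free phenol; 9 has a mirror plane through C1 and C4, so both activated positions are equivalent and one equivalent of NIS at low temperature should give a single mono-iodide.

Step 7
Reactants: 10 1-[4-hydroxy-3-iodo-2,6-bis(methoxymethoxy)phenyl]ethan-1-one; 11 myrcene (7-methyl-3-methylideneocta-1,6-diene)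
Product: 14 (R)-1-[4,6-bis(methoxymethoxy)-2-(6-methylhepta-1,5-dien-2-yl)-2,3-dihydro-1-benzofuran-5-yl]ethan-1-one, via arylpalladium(II) iodide 12 (not isolated), via π-allylpalladium complex 13 (not isolated)
Conditions: Pd2(dba)3·CHCl3 (5 mol %), chiral sulfinamide–phosphine ligand (TY-Phos type, 12 mol %, antipode giving 2R), K2CO3 (2 equiv), 11 (3 equiv), degassed toluene, 70 °C
Reagents that add atoms: none
Why: Pd(0) inserts into the C–I bond of 10, the aryl–Pd species 12 adds across the monosubstituted vinyl group of myrcene at its terminal CH2 (Heck-type migratory insertion), and the resulting syn-π-allylpalladium complex 13 is captured at its internal terminus by the neighbouring phenoxide (Tsuji–Trost C–O bond formation), which releases Pd(0). The closest known reaction type is the Larock heteroannulation of o-halophenols with 1,3-dienes in its enantioselective Heck/Tsuji–Trost form with chiral sulfinamide–phosphine ligands, which converts isoprene into 2-isopropenyl-2,3-dihydrobenzofurans and is applied here to a new iodophenol and to myrcene. The dihydrofuran ring closes by 5-exo attack of the phenoxide oxygen on the allyl terminus that bears the ArCH2 group, the alternative attack at the CH2 terminus requiring a seven-membered ring. The only new stereocentre, C2, is set under catalyst control: the diastereomeric π-allyl complexes interconvert by η3–η1–η3 isomerisation through the unsubstituted CH2 terminus, and the chiral ligand decides which face the oxygen attacks. The step needs insertion at the vinyl CH2 rather than at the 1,1-disubstituted or the remote trisubstituted alkene, which the sterics of the diene secure, and closure through the oxygen para to the acetyl group, which is secured because that is the only free hydroxyl (the other two are MOM ethers) and because the symmetry of 9 places the iodine next to it.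

Step 8
Reactants: 14 (R)-1-[4,6-bis(methoxymethoxy)-2-(6-methylhepta-1,5-dien-2-yl)-2,3-dihydro-1-benzofuran-5-yl]ethan-1-one
Product: 15 (R)-1-[4,6-dihydroxy-2-(6-methylhepta-1,5-dien-2-yl)-2,3-dihydro-1-benzofuran-5-yl]ethan-1-one
Conditions: HCl (1.25 M in MeOH, 4 equiv), MeOH/THF, 0 °C → rt
Reagents that add atoms: none
Why: Acid-catalysed acetal exchange (MOM solvolysis) with methanol; both acetals are ortho to the ketone and should cleave under conditions mild enough to leave the allylic aryl ether, both alkenes and the stereocentre untouched.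

Step 9
Reactants: 5 6-ethyl-4-hydroxy-5-methyl-2H-pyran-2-one; 15 (R)-1-[4,6-dihydroxy-2-(6-methylhepta-1,5-dien-2-yl)-2,3-dihydro-1-benzofuran-5-yl]ethan-1-one
Product: 18 3-{[(2R)-5-acetyl-4,6-dihydroxy-2-(6-methylhepta-1,5-dien-2-yl)-2,3-dihydro-1-benzofuran-7-yl]methyl}-6-ethyl-4-hydroxy-5-methyl-2H-pyran-2-one (CNP0294086.1), via Mannich base 16 (not isolated), via methylidenepyrandione 17 (not isolated)
Conditions: 5, Eschenmoser's salt (1.05 equiv), MeCN, rt; then 15, 50 °C
Reagents that add atoms: N,N-dimethylmethyleneiminium iodide (Eschenmoser's salt) C=[N+](C)C.[I-]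
Why: Three-component Mannich/elimination/Michael methylene bridging: the pyrone C3 is aminomethylated to 16, loss of dimethylamine gives the methide 17, and the only free aromatic carbon of 15 (C7, activated by O1 and the 6-OH) adds to it in a conjugate Friedel–Crafts fashion, so only one constitution can form and the remote stereocentre is untouched.

**Compound list**

1 | methyl 3-oxopentanoate | CCC(=O)CC(=O)OC | starting material
2 | N-methoxy-N-methylpropanamide | CCC(=O)N(C)OC | starting material
3 | sodium lithium dianion (bis-enolate) of 1 | CC=C([O-])C=C([O-])OC.[Na+].[Li+] | intermediate (not isolated)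
4 | methyl 4-methyl-3,5-dioxoheptanoate (racemic, enolisable) | CCC(=O)C(C)C(=O)CC(=O)OC | intermediate
5 | 6-ethyl-4-hydroxy-5-methyl-2H-pyran-2-one | CCc1oc(=O)cc(O)c1C | intermediate
6 | 1-(2,4,6-trihydroxyphenyl)ethan-1-one | CC(=O)c1c(O)cc(O)cc1O | starting material
7 | 1-{2,6-dihydroxy-4-[(triisopropylsilyl)oxy]phenyl}ethan-1-one | CC(=O)c1c(O)cc(O[Si](C(C)C)(C(C)C)C(C)C)cc1O | intermediate
8 | 1-{2,6-bis(methoxymethoxy)-4-[(triisopropylsilyl)oxy]phenyl}ethan-1-one | CC(=O)c1c(OCOC)cc(O[Si](C(C)C)(C(C)C)C(C)C)cc1OCOC | intermediate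
9 | 1-[4-hydroxy-2,6-bis(methoxymethoxy)phenyl]ethan-1-one | CC(=O)c1c(OCOC)cc(O)cc1OCOC | intermediate
10 | 1-[4-hydroxy-3-iodo-2,6-bis(methoxymethoxy)phenyl]ethan-1-one | CC(=O)c1c(OCOC)cc(O)c(I)c1OCOC | intermediate
11 | myrcene (7-methyl-3-methylideneocta-1,6-diene) | C=CC(=C)CCC=C(C)C | starting material
12 | arylpalladium(II) iodide from 10 (phosphine ligand omitted) | CC(=O)c1c(OCOC)cc(O)c([Pd]I)c1OCOC | intermediate (not isolated)
13 | π-allylpalladium complex (drawn as its η1 form, phosphine ligand omitted) | CC(=O)c1c(OCOC)cc(O)c(CC([Pd]I)C(=C)CCC=C(C)C)c1OCOC | intermediate (not isolated)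
14 | (R)-1-[4,6-bis(methoxymethoxy)-2-(6-methylhepta-1,5-dien-2-yl)-2,3-dihydro-1-benzofuran-5-yl]ethan-1-one | C=C(CCC=C(C)C)[C@H]1Cc2c(OCOC)c(C(C)=O)c(OCOC)cc2O1 | intermediate
15 | (R)-1-[4,6-dihydroxy-2-(6-methylhepta-1,5-dien-2-yl)-2,3-dihydro-1-benzofuran-5-yl]ethan-1-one | C=C(CCC=C(C)C)[C@H]1Cc2c(O)c(C(C)=O)c(O)cc2O1 | intermediate
16 | 3-[(dimethylamino)methyl]-6-ethyl-4-hydroxy-5-methyl-2H-pyran-2-one | CCc1oc(=O)c(CN(C)C)c(O)c1C | intermediate (not isolated)
17 | 6-ethyl-5-methyl-3-methylidene-2H-pyran-2,4(3H)-dione | CCC1=C(C)C(=O)C(=C)C(=O)O1 | intermediate (not isolated)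
18 | 3-{[(2R)-5-acetyl-4,6-dihydroxy-2-(6-methylhepta-1,5-dien-2-yl)-2,3-dihydro-1-benzofuran-7-yl]methyl}-6-ethyl-4-hydroxy-5-methyl-2H-pyran-2-one (CNP0294086.1) | C=C(CCC=C(C)C)[C@H]1Cc2c(O)c(C(C)=O)c(O)c(Cc3c(O)c(C)c(CC)oc3=O)c2O1 | target

**Step count and risks**

Total step count: 9. Longest linear sequence: 7 steps (6 → 7 → 8 → 9 → 10 → 14 → 15 → 18; steps 3–9). The pyrone branch (steps 1–2) joins at step 9.

Steps most likely to fail:

1. Step 7. The risk is insufficient enantiofacial control in the C–O bond-forming allylic substitution next to a fully substituted arene, together with competing β-hydride elimination to an open-chain aryl diene and protodeiodination of the electron-rich iodide. The fallback gives up catalyst-controlled induction and takes the stereocentre from a resolution. It sets out from 10 and 11: ligand-free Jeffery–Larock conditions (Pd(OAc)2, n-Bu4NCl, K2CO3, DMF, 80 °C) should give racemic 1-[4,6-bis(methoxymethoxy)-2-(6-methylhepta-1,5-dien-2-yl)-2,3-dihydro-1-benzofuran-5-yl]ethan-1-one F1. Preparative SFC on a polysaccharide chiral stationary phase should then separate the (R)-enantiomer, which is 14 and rejoins the route there, from (S)-1-[4,6-bis(methoxymethoxy)-2-(6-methylhepta-1,5-dien-2-yl)-2,3-dihydro-1-benzofuran-5-yl]ethan-1-one F2.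

2. Step 9. The risk is symmetrical homo-coupling: the methide 17 may be trapped by a second pyrone, or two arenes may be bridged, which would consume the valuable fragment 15. The fallback fixes the bridging carbon on the arene first, so that no symmetrical dimer can form. It sets out from 15: Vilsmeier–Haack formylation (POCl3, DMF, EtOAc, 0 °C → rt, then aq. NaOAc) at C7, the only free aromatic position, should give (R)-5-acetyl-4,6-dihydroxy-2-(6-methylhepta-1,5-dien-2-yl)-2,3-dihydro-1-benzofuran-7-carbaldehyde F3. An organocatalytic three-component reductive alkylation with 5 and Hantzsch ester (L-proline cat., CH2Cl2, rt) then proceeds through the Knoevenagel adduct (R)-3-{[5-acetyl-4,6-dihydroxy-2-(6-methylhepta-1,5-dien-2-yl)-2,3-dihydro-1-benzofuran-7-yl]methylidene}-6-ethyl-5-methyl-2H-pyran-2,4(3H)-dione F4. This is reduced in the flask by hydride transfer and comes back to the route at 18.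

3. Step 8. The risk is acid-promoted side reactions during acetal solvolysis: Markovnikov addition to the trisubstituted alkene, ionisation of the allylic aryl ether with loss of enantiopurity, or addition of the liberated 4-OH to the 1,1-disubstituted alkene. The fallback replaces the acid-labile acetal by a fluoride-labile one before the sensitive side chain exists. It sets out from 7:
   - SEMCl/NaH (THF/DMF, 0 °C) should give 1-{2,6-bis{[2-(trimethylsilyl)ethoxy]methoxy}-4-[(triisopropylsilyl)oxy]phenyl}ethan-1-one F5.
   - Buffered TBAF/AcOH at 0 °C should remove only the aryl TIPS group, giving 1-{4-hydroxy-2,6-bis{[2-(trimethylsilyl)ethoxy]methoxy}phenyl}ethan-1-one F6.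
   - NIS should give 1-{4-hydroxy-3-iodo-2,6-bis{[2-(trimethylsilyl)ethoxy]methoxy}phenyl}ethan-1-one F7.
   - The heteroannulation of step 7 with 11 should give (R)-1-{2-(6-methylhepta-1,5-dien-2-yl)-4,6-bis{[2-(trimethylsilyl)ethoxy]methoxy}-2,3-dihydro-1-benzofuran-5-yl}ethan-1-one F8.
   - TBAF in THF/DMPU at 60 °C should unmask both phenols by fluoride-triggered fragmentation under basic, non-ionising conditions, returning to the route at 15.

**Further compounds**

F1 | step 7 | racemic 1-[4,6-bis(methoxymethoxy)-2-(6-methylhepta-1,5-dien-2-yl)-2,3-dihydro-1-benzofuran-5-yl]ethan-1-one | C=C(CCC=C(C)C)C1Cc2c(OCOC)c(C(C)=O)c(OCOC)cc2O1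
F2 | step 7 | (S)-1-[4,6-bis(methoxymethoxy)-2-(6-methylhepta-1,5-dien-2-yl)-2,3-dihydro-1-benzofuran-5-yl]ethan-1-one | C=C(CCC=C(C)C)[C@@H]1Cc2c(OCOC)c(C(C)=O)c(OCOC)cc2O1
F3 | step 9 | (R)-5-acetyl-4,6-dihydroxy-2-(6-methylhepta-1,5-dien-2-yl)-2,3-dihydro-1-benzofuran-7-carbaldehyde | C=C(CCC=C(C)C)[C@H]1Cc2c(O)c(C(C)=O)c(O)c(C=O)c2O1
F4 | step 9 | (R)-3-{[5-acetyl-4,6-dihydroxy-2-(6-methylhepta-1,5-dien-2-yl)-2,3-dihydro-1-benzofuran-7-yl]methylidene}-6-ethyl-5-methyl-2H-pyran-2,4(3H)-dione | C=C(CCC=C(C)C)[C@H]1Cc2c(O)c(C(C)=O)c(O)c(C=C3C(=O)OC(CC)=C(C)C3=O)c2O1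
F5 | step 8 | 1-{2,6-bis{[2-(trimethylsilyl)ethoxy]methoxy}-4-[(triisopropylsilyl)oxy]phenyl}ethan-1-one | CC(=O)c1c(OCOCC[Si](C)(C)C)cc(O[Si](C(C)C)(C(C)C)C(C)C)cc1OCOCC[Si](C)(C)C
F6 | step 8 | 1-{4-hydroxy-2,6-bis{[2-(trimethylsilyl)ethoxy]methoxy}phenyl}ethan-1-one | CC(=O)c1c(OCOCC[Si](C)(C)C)cc(O)cc1OCOCC[Si](C)(C)C
F7 | step 8 | 1-{4-hydroxy-3-iodo-2,6-bis{[2-(trimethylsilyl)ethoxy]methoxy}phenyl}ethan-1-one | CC(=O)c1c(OCOCC[Si](C)(C)C)cc(O)c(I)c1OCOCC[Si](C)(C)C
F8 | step 8 | (R)-1-{2-(6-methylhepta-1,5-dien-2-yl)-4,6-bis{[2-(trimethylsilyl)ethoxy]methoxy}-2,3-dihydro-1-benzofuran-5-yl}ethan-1-one | C=C(CCC=C(C)C)[C@H]1Cc2c(OCOCC[Si](C)(C)C)c(C(C)=O)c(OCOCC[Si](C)(C)C)cc2O1
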